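**Assumption (one line):** (E)-geranylacetone and (E,E)-farnesol are commercial. The Z-selective olefination in Step 1 is taken to give about 5:1 Z:E, with the Z ester separated on AgNO3–silica.

## Retrosynthetic overview
1. Colleterpenol ⇒ desulfonylation of macrocyclic allylic sulfone **18**. The 14-membered ring is closed last, by intramolecular SN2 opening of cis-epoxide **17** at the secondary epoxide carbon by the allylic sulfonyl carbanion. This inverts the ring carbon and sets the (S)-carbinol/(R)-ring-CH pair.
2. **17** ⇒ Cu-catalysed allyl–alkyl coupling of the Grignard from ω-chloride **12** with cis-epoxy tosylate **7** (C13–C14 bond), then conversion of the TBS ether to the allylic sulfone.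
3. **7** ⇒ Sharpless asymmetric epoxidation of (2Z,6E)-farnesol **4**, which breaks the mirror symmetry of an achiral alkene ⇒ Z-selective olefination of geranylacetone **1**.
4. **12** ⇒ (E,E)-farnesol via SeO2 oxidation of the terminal gem-dimethyl group, which differentiates its two methyls. Rings formed: only the 14-membered carbocycle, in Step 12.

## Forward route

**Step 1**
Reactants: **1** (E)-geranylacetone; **2** methyl bis(2,2,2-trifluoroethyl)phosphonoacetate
Product: **3** methyl (2Z,6E)-farnesoate
Conditions: **2**, KHMDS, 18-crown-6, THF, –78 °C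
Reagents that add atoms: none beyond **2**
Why: Still–Gennari-type Horner–Wadsworth–Emmons olefination of the methyl ketone with an electron-poor phosphonate favours the Z-trisubstituted enoate. The C6 alkene is untouched.

**Step 2**
Reactants: **3**
Product: **4** (2Z,6E)-farnesol
Conditions: DIBAL-H, CH2Cl2, –78 °C
Reagents that add atoms: none (hydride only)
Why: 1,2-reduction of the ester to the allylic alcohol leaves the alkene geometry unchanged.

**Step 3**
Reactants: **4**
Product: **5** {(2R,3S)-3-[(3E)-4,8-dimethylnona-3,7-dienyl]-3-methyloxiran-2-yl}methanol (cis-epoxide)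
Conditions: Ti(OiPr)4 (10 mol%), D-(–)-DET, TBHP, 3 Å MS, CH2Cl2, –20 °C, 3 d
Reagents that add atoms: tert-butyl hydroperoxide, CC(C)(C)OO (source of the epoxide O)
Why: Sharpless asymmetric epoxidation is selective for the allylic-alcohol alkene. D-(–)-DET delivers O to one enantioface, which sets C2 (R) and C3 (S). The C3 (S) centre becomes the target carbinol, and the Z geometry makes the epoxide cis, which is what the later inversion requires.

**Step 4**
Reactants: **5**; **6** p-toluenesulfonyl chloride (from toluene)
Product: **7** (2R,3S)-epoxy tosylate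
Conditions: **6**, Et3N, DMAP (cat.), CH2Cl2, 0 °C
Reagents that add atoms: TsCl, Cc1ccc(cc1)S(=O)(=O)Cl
Why: Selective sulfonylation of the primary alcohol leaves the epoxide intact.

**Step 5**
Reactants: **8** (2E,6E)-farnesol; **9** TBSCl
Product: **10** farnesyl TBS ether
Conditions: **9**, imidazole, DMF, 25 °C
Reagents that add atoms: TBSCl, CC(C)(C)[Si](C)(C)Cl
Why: Silyl protection of the allylic alcohol, needed for the Grignard in Step 8.

**Step 6**
Reactants: **10**
Product: **11** (2E,6E,10E)-12-OTBS-2,6,10-trimethyldodeca-2,6,10-trien-1-ol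
Conditions: SeO2 (0.3 equiv), TBHP, CH2Cl2, 0 → 25 °C
Reagents that add atoms: TBHP, CC(C)(C)OO; SeO2, O=[Se]=O
Why: Sharpless–Umbreit allylic oxidation differentiates the two methyls of the terminal isopropylidene and hydroxylates the methyl trans to the chain (E-CH2OH). The other trisubstituted alkenes are deactivated or more hindered.

**Step 7**
Reactants: **11**
Product: **12** (2E,6E,10E)-1-chloro-12-OTBS-2,6,10-trimethyldodeca-2,6,10-triene
Conditions: (i) MsCl, Et3N, CH2Cl2, –20 °C; (ii) LiCl, DMF, 0 °C (one pot)
Reagents that add atoms: LiCl, [Li+].[Cl-] (MsCl, CS(=O)(=O)Cl, activates and leaves as mesylate)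
Why: The allylic mesylate is displaced by chloride via SN2 without allylic transposition.

**Step 8**
Reactants: **12**; **7**
Product: **13** TBS ether of (2E,6E,10E)-3,7,11-trimethyl-13-[(2R,3S)-3-methyl-3-(4,8-dimethylnona-3,7-dienyl)oxiran-2-yl]trideca-2,6,10-trien-1-ol
Conditions: (i) Mg, THF, 0 °C, to form the allylic Grignard from **12**; (ii) add to **7**, Li2CuCl4 (5 mol%), THF, –20 → 0 °C
Reagents that add atoms: none (Mg leaves as salt)
Why: Kochi–Schlosser Cu-catalysed Grignard/alkyl-tosylate coupling. Attack occurs at the primary allylic terminus (α-selective) and retains the E alkene. It displaces the primary tosylate in preference to the hindered trisubstituted epoxide, which is retained unchanged (no stereocentre involved).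

**Step 9**
Reactants: **13**
Product: **14** allylic alcohol
Conditions: TBAF, THF, 0 → 25 °C
Reagents that add atoms: none
Why: Fluoride desilylation; the epoxide is inert.

**Step 10**
Reactants: **14**
Product: **15** allylic chloride
Conditions: (i) MsCl, Et3N, CH2Cl2, –20 °C; (ii) LiCl, DMF, 0 °C
Reagents that add atoms: LiCl, [Li+].[Cl-]
Why: Same mild SN2 chlorination as Step 7.

**Step 11**
Reactants: **15**; **16** sodium benzenesulfinate (from benzene)
Product: **17** epoxy allylic phenyl sulfone
Conditions: **16**, DMF, 25 °C
Reagents that add atoms: PhSO2Na, [Na+].[O-]S(=O)c1ccccc1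
Why: The sulfinate S-alkylates the primary allylic chloride by SN2 and retains the E alkene. This installs the carbanion precursor for the ring closure.

**Step 12**
Reactants: **17**
Product: **18** macrocyclic sulfone, a 14-membered ring with the tertiary alcohol and a C2 phenylsulfonyl group (C–SO2Ph epimers)
Conditions: LiHMDS (4 equiv), HMPA (10 equiv), THF, 2 mM (syringe-pump addition), –78 → 25 °C, then 40 °C
Reagents that add atoms: none
Why: The allylic α-sulfonyl carbanion attacks the less hindered secondary epoxide carbon, not the tertiary one, with SN2 inversion. This sets the ring carbon as S, and the retained C–O bond keeps the carbinol S.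
Proposed new method: This is an intramolecular version of alkylation of a sulfonyl carbanion with a 2,2,3-trisubstituted epoxide. The TS is a 14-membered ring, and high dilution plus HMPA-separated Li+ compensate for the hindered neopentyl-like epoxide carbon. The closest known reactions are sulfonyl-carbanion opening of terminal epoxides and macrocyclic allylic sulfone alkylations in cembranoid synthesis.

**Step 13**
Reactants: **18**
Product: **19** colleterpenol
Conditions: Pd(dppp)Cl2 (10 mol%), LiBHEt3, THF, 0 °C
Reagents that add atoms: none (hydride only)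
Why: Pd-catalysed hydrogenolysis of the allylic sulfone via a π-allyl. Hydride is delivered to the less hindered secondary terminus, so the trisubstituted E alkene stays in place. Both C–SO2Ph epimers converge, and the stereocentres at C(OH) and the ring CH are untouched.

## Compound list
| # | Name | SMILES | Role |
|---|---|---|---|
| 1 | (5E)-6,10-dimethylundeca-5,9-dien-2-one (geranylacetone) | CC(C)=CCC/C(C)=C/CCC(C)=O | starting material |
| 2 | methyl bis(2,2,2-trifluoroethyl)phosphonoacetate | COC(=O)CP(=O)(OCC(F)(F)F)OCC(F)(F)F | starting material |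
| 3 | methyl (2Z,6E)-farnesoate | CC(C)=CCC/C(C)=C/CC/C(C)=C\C(=O)OC | intermediate |
| 4 | (2Z,6E)-farnesol | CC(C)=CCC/C(C)=C/CC/C(C)=C\CO | intermediate |
| 5 | (2R,3S)-cis-2,3-epoxy-(6E)-farnesol | OC[C@H]1O[C@@]1(C)CC/C=C(\C)CC/C=C(C)C | intermediate |
| 6 | p-toluenesulfonyl chloride | Cc1ccc(cc1)S(=O)(=O)Cl | starting material (toluene-derived) |
| 7 | (2R,3S)-epoxy tosylate | Cc1ccc(cc1)S(=O)(=O)OC[C@H]1O[C@@]1(C)CC/C=C(\C)CC/C=C(C)C | intermediate |
| 8 | (2E,6E)-farnesol | CC(C)=CCC/C(C)=C/CC/C(C)=C/CO | starting material |
| 9 | tert-butyldimethylsilyl chloride | CC(C)(C)[Si](C)(C)Cl | starting material |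
| 10 | farnesyl TBS ether | CC(C)=CCC/C(C)=C/CC/C(C)=C/CO[Si](C)(C)C(C)(C)C | intermediate |
| 11 | 12-hydroxy-farnesyl TBS ether | OC/C(C)=C/CC/C(C)=C/CC/C(C)=C/CO[Si](C)(C)C(C)(C)C | intermediate |
| 12 | 12-chloro-farnesyl TBS ether | ClC/C(C)=C/CC/C(C)=C/CC/C(C)=C/CO[Si](C)(C)C(C)(C)C | intermediate |
| 13 | coupled epoxy TBS ether | CC(C)(C)[Si](C)(C)OC/C=C(\C)CC/C=C(\C)CC/C=C(\C)CC[C@H]1O[C@@]1(C)CC/C=C(\C)CC/C=C(C)C | intermediate |
| 14 | epoxy allylic alcohol | OC/C=C(\C)CC/C=C(\C)CC/C=C(\C)CC[C@H]1O[C@@]1(C)CC/C=C(\C)CC/C=C(C)C | intermediate |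
| 15 | epoxy allylic chloride | ClC/C=C(\C)CC/C=C(\C)CC/C=C(\C)CC[C@H]1O[C@@]1(C)CC/C=C(\C)CC/C=C(C)C | intermediate |
| 16 | sodium benzenesulfinate | [Na+].[O-]S(=O)c1ccccc1 | starting material (benzene-derived) |
| 17 | epoxy allylic phenyl sulfone | O=S(=O)(c1ccccc1)C/C=C(\C)CC/C=C(\C)CC/C=C(\C)CC[C@H]1O[C@@]1(C)CC/C=C(\C)CC/C=C(C)C | intermediate |
| 18 | macrocyclic sulfone (C–SO2Ph epimeric) | CC(C)=CCC/C(C)=C/CC[C@](C)(O)[C@H]1C(S(=O)(=O)c2ccccc2)/C=C(\C)CC/C=C(\C)CC/C=C(\C)CC1 | intermediate |
| 19 | colleterpenol | CC(C)=CCC/C(C)=C/CC[C@](C)(O)[C@H]1C/C=C(\C)CC/C=C(\C)CC/C=C(\C)CC1 | target |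

## Totals
Total steps: 13. Longest linear sequence: 10 (geranylacetone → Z-ester → Z-farnesol → epoxy alcohol → tosylate → coupling → desilylation → chloride → sulfone → macrocyclisation → desulfonylation).

## Three steps most likely to fail
1. **Step 12 (macrocyclic epoxide opening).** The epoxide carbon is hindered, and oligomerisation or base-induced epoxide isomerisation may compete.
   Fallback: change the order of bond formation. First open the O-silylated cis-epoxide intermolecularly with the lithiated farnesyl phenyl sulfone (HMPA, 1 M) to form the C1–C2 bond. Then close the ring at C13–C14 by Kato-type intramolecular sulfone alkylation (allylic sulfone at C13, primary iodide at C14), and remove the sulfone.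
2. **Steps 1 and 3 (Z-selective olefination of a ketone, then AE of a Z-allylic alcohol).** Z:E selectivity, and the rate and ee of the AE, are modest for Z substrates.
   Fallback: build (2Z,6E)-farnesol by syn-methylcupration (MeMgBr/CuI) of the alkynol R–C≡C–CH2OH (R = homogeranyl), which gives the Z-trisubstituted allylic alcohol stereospecifically, before the same AE.
3. **Step 8 (Cu-catalysed allylic Grignard coupling).** Risks are α/γ regiochemistry, E→Z scrambling of the C11=C12 alkene through the 1,3-shift, and Mg-halide opening of the epoxide.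
   Fallback: use a Biellmann-type route instead. Convert **12** to the ω-phenylsulfone, alkylate its anion with **7**, and remove the sulfone with Pd/LiBHEt3.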